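**Retrosynthetic overview**

Locants are those of the bicyclo[3.2.1]octane: C-1 (OMe bridgehead), C-2 (C=O), C-3 (OMe), C-4 (CH2), C-5 (allyl bridgehead), C-6 (Me), C-7 (aryl), C-8 (OAc). The target is traced back, through C-3 protonation after 1,4-reduction, acetylation and a Stork–Danheiser removal of a temporary C-4 carbonyl, to a bicyclic 8-hydroxy-3-methoxy-2,4-dione.
Key disconnection: the C-5–C-8 and C-2–C-3 bonds are cut together, which opens both rings to an acyclic methoxymethyl ketone that carries an α-formyl ester. Forward, one base treatment closes the cyclopentane first (aldol, C-5 to C-8) and the cyclohexanone second (Dieckmann, C-3 to C-2).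
Enabling feature: in the six-membered ring C-1/C-2/C-3/C-4/C-5/C-8 the ketone carbon C-2 and the carbinol carbon C-8 both sit on the quaternary C-1(OMe), a latent ester and aldehyde on one carbon. C-3 and C-5 both flank C-4, so a temporary C-4 ketone turns both into enolate carbons.
The acyclic precursor comes from a chelation-controlled Ireland–Claisen rearrangement of an (R,Z)-allylic α-methoxy ester (sets C-1 and C-7), cross-metathesis to an enone, and anti-selective cuprate addition with enolate allylation (sets C-6).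

Key step: step 14

Remark: the bicyclic and monocyclic 2-methoxy-1,3-diketones are drawn as one enol tautomer each; the acyl α-carbon of the Claisen substrate and C-5 of the acyclic ketones are stereochemically irrelevant mixtures that are erased by enolisation.

**Route**

Step 1
Reactants: 1 dimethyl 2-methoxymalonate
Product: 2 2-methoxypropane-1,3-diol
Conditions: LiAlH4, THF, 0 °C to reflux; then H2O/NaOH work-up
Reagents that add atoms: none
Why: Hydride reduction of both ester groups of a 2-alkoxymalonate to the 2-alkoxy-1,3-diol should proceed without complication, and no stereocenter is formed.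

Step 2
Reactants: 2 2-methoxypropane-1,3-diol
Product: 3 rac-3-[(tert-butyldimethylsilyl)oxy]-2-methoxypropan-1-ol
Conditions: NaH (1 equiv), TBSCl (1 equiv), THF, 0 °C to rt
Reagents that add atoms: tert-butyldimethylsilyl chloride CC(C)(C)[Si](C)(C)Cl
Why: Monosilylation of a symmetrical diol through its monosodium alkoxide should stop at one silyl ether, and the racemic stereocenter formed here is erased in step 8.

Step 3
Reactants: 3 rac-3-[(tert-butyldimethylsilyl)oxy]-2-methoxypropan-1-ol
Product: 4 rac-3-[(tert-butyldimethylsilyl)oxy]-2-methoxypropanoic acid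
Conditions: TEMPO (cat.), PhI(OAc)2, MeCN/H2O, rt
Reagents that add atoms: water O
Why: Nitroxyl-catalysed oxidation of the primary alcohol through the aldehyde hydrate should give the acid and leave the silyl and methyl ethers untouched.

Step 4
Reactants: 5 N,2-dimethoxy-N-methylacetamide
Product: 6 1-methoxybut-3-en-2-one
Conditions: CH2=CHMgBr, THF, −78 to 0 °C; inverse quench into cold 1 M HCl
Reagents that add atoms: vinylmagnesium bromide C=C[Mg]Br
Why: Weinreb ketone synthesis, in which the chelated tetrahedral adduct survives until the acidic quench so that only one vinyl group is delivered.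

Step 5
Reactants: 7 4-iodo-1,2-dimethoxybenzene; 8 (R)-but-3-yn-2-ol
Product: 9 (R)-4-(3,4-dimethoxyphenyl)but-3-yn-2-ol
Conditions: PdCl2(PPh3)2 (cat.), CuI (cat.), Et3N, THF, rt
Reagents that add atoms: none
Why: Sonogashira coupling of an aryl iodide with a terminal alkyne, which does not touch the propargylic stereocenter of 8.

Step 6
Reactants: 9 (R)-4-(3,4-dimethoxyphenyl)but-3-yn-2-ol
Product: 10 (2R,3Z)-4-(3,4-dimethoxyphenyl)but-3-en-2-ol
Conditions: H2 (1 atm), Pd/CaCO3 poisoned with Pb(OAc)2, quinoline, EtOAc, rt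
Reagents that add atoms: none
Why: Lindlar semihydrogenation adds hydrogen syn on the poisoned palladium surface and should stop at the (Z)-alkene, with the carbinol stereocenter unaffected.

Step 7
Reactants: 10 (2R,3Z)-4-(3,4-dimethoxyphenyl)but-3-en-2-ol; 4 rac-3-[(tert-butyldimethylsilyl)oxy]-2-methoxypropanoic acid
Product: 11 (2R,3Z)-4-(3,4-dimethoxyphenyl)but-3-en-2-yl 3-[(tert-butyldimethylsilyl)oxy]-2-methoxypropanoate
Conditions: DCC, DMAP (cat.), CH2Cl2, 0 °C to rt
Reagents that add atoms: none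
Why: Steglich esterification acylates the secondary allylic alcohol with retention at the carbinol carbon, and the mixed configuration at the acyl α-carbon is erased in step 8.

Step 8
Reactants: 11 (2R,3Z)-4-(3,4-dimethoxyphenyl)but-3-en-2-yl 3-[(tert-butyldimethylsilyl)oxy]-2-methoxypropanoate
Product: 13 (2S,3S,4E)-2-{[(tert-butyldimethylsilyl)oxy]methyl}-3-(3,4-dimethoxyphenyl)-2-methoxyhex-4-enoic acid, via silyl ketene acetal 12 (not isolated)
Conditions: LiN(SiMe3)2, Me3SiCl, THF, −78 to 40 °C; then dilute aqueous citric acid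
Reagents that add atoms: none
Why: Ireland–Claisen rearrangement in which lithium chelation by the α-methoxy group gives the (Z)-silyl ketene acetal, and the chair transition state with the carbinol methyl equatorial and the aryl group of the (Z)-alkene axial should transfer the (R)-carbinol chirality to the quaternary C-2 and to C-3 and give the (E)-propenyl group.

Step 9
Reactants: 13 (2S,3S,4E)-2-{[(tert-butyldimethylsilyl)oxy]methyl}-3-(3,4-dimethoxyphenyl)-2-methoxyhex-4-enoic acid
Product: 14 methyl (2S,3S,4E)-2-{[(tert-butyldimethylsilyl)oxy]methyl}-3-(3,4-dimethoxyphenyl)-2-methoxyhex-4-enoate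
Conditions: Me3SiCHN2, MeOH/toluene, 0 °C
Reagents that add atoms: (trimethylsilyl)diazomethane C[Si](C)(C)C=[N+]=[N-]
Why: Diazoalkane esterification of the hindered acid proceeds under neutral conditions and touches no stereocenter.

Step 10
Reactants: 14 methyl (2S,3S,4E)-2-{[(tert-butyldimethylsilyl)oxy]methyl}-3-(3,4-dimethoxyphenyl)-2-methoxyhex-4-enoate; 6 1-methoxybut-3-en-2-one
Product: 15 methyl (2S,3S,4E)-2-{[(tert-butyldimethylsilyl)oxy]methyl}-3-(3,4-dimethoxyphenyl)-2,7-dimethoxy-6-oxohept-4-enoate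
Conditions: second-generation Hoveyda–Grubbs catalyst RuCl2(H2IMes)(=CH–C6H4-2-OiPr) (cat.), excess 6, CH2Cl2, 40 °C
Reagents that add atoms: none
Why: Olefin cross-metathesis between the only alkene of 14 and the electron-poor vinyl ketone should give the (E)-enone with loss of propene.

Step 11
Reactants: 15 methyl (2S,3S,4E)-2-{[(tert-butyldimethylsilyl)oxy]methyl}-3-(3,4-dimethoxyphenyl)-2,7-dimethoxy-6-oxohept-4-enoate
Product: 17 methyl (2S,3S,4R,5RS)-2-{[(tert-butyldimethylsilyl)oxy]methyl}-3-(3,4-dimethoxyphenyl)-2,7-dimethoxy-4-methyl-6-oxo-5-(prop-2-en-1-yl)heptanoate, via lithium enolate 16 (not isolated)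
Conditions: Me2CuLi (from MeLi and CuI), Et2O, −78 °C; then allyl bromide, DMPU, THF, −78 to −20 °C
Reagents that add atoms: lithium dimethylcuprate [Li+].C[Cu-]C; allyl bromide C=CCBr
Why: Tandem cuprate 1,4-addition and C-allylation of the regiodefined enolate, in which the methyl group should add anti to the bulky quaternary C-2 substituent in the conformer with the C-3 hydrogen inside (setting C-4 as R), while C-5 forms as a mixture that is erased in step 14.

Step 12
Reactants: 17 methyl (2S,3S,4R,5RS)-2-{[(tert-butyldimethylsilyl)oxy]methyl}-3-(3,4-dimethoxyphenyl)-2,7-dimethoxy-4-methyl-6-oxo-5-(prop-2-en-1-yl)heptanoate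
Product: 18 methyl (2S,3S,4R,5RS)-3-(3,4-dimethoxyphenyl)-2-(hydroxymethyl)-2,7-dimethoxy-4-methyl-6-oxo-5-(prop-2-en-1-yl)heptanoate
Conditions: HF·pyridine, THF, 0 °C to rt
Reagents that add atoms: none
Why: Fluoride-mediated desilylation under slightly acidic conditions frees the primary alcohol and avoids retro-aldol loss of formaldehyde from the β-hydroxy ester.

Step 13
Reactants: 18 methyl (2S,3S,4R,5RS)-3-(3,4-dimethoxyphenyl)-2-(hydroxymethyl)-2,7-dimethoxy-4-methyl-6-oxo-5-(prop-2-en-1-yl)heptanoate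
Product: 19 methyl (2S,3S,4R,5RS)-3-(3,4-dimethoxyphenyl)-2-formyl-2,7-dimethoxy-4-methyl-6-oxo-5-(prop-2-en-1-yl)heptanoate
Conditions: Dess–Martin periodinane, CH2Cl2, 0 °C to rt
Reagents that add atoms: none
Why: Dess–Martin oxidation converts the neopentyl primary alcohol into the non-enolisable α-formyl ester under neutral conditions without touching C-2.

Step 14
Reactants: 19 methyl (2S,3S,4R,5RS)-3-(3,4-dimethoxyphenyl)-2-formyl-2,7-dimethoxy-4-methyl-6-oxo-5-(prop-2-en-1-yl)heptanoate
Product: 21 (1S,5S,6R,7S,8S)-7-(3,4-dimethoxyphenyl)-4,8-dihydroxy-1,3-dimethoxy-6-methyl-5-(prop-2-en-1-yl)bicyclo[3.2.1]oct-3-en-2-one, via cyclopentanol aldol adduct 20 (not isolated)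
Conditions: KN(SiMe3)2 (3 equiv), THF, −78 to 0 °C; then 1 M HCl
Reagents that add atoms: none
Why: The base forms the ketone enolates reversibly; the C-5 enolate adds to the neopentyl aldehyde (aldol, C-5–C-8 bond) to give the potassium-chelated aldolate of 20, whose C-3 enolate then attacks the remaining methyl ester (Dieckmann condensation, C-2–C-3 bond), and deprotonation of the resulting 2-methoxy-1,3-diketone after loss of methoxide makes the sequence irreversible. The closest known reaction types are the base-mediated cyclisation of δ-keto esters to cyclohexane-1,3-diones and the (3+3) annulation of the two α-positions of a ketone with a malonyl unit (Effenberger-type cyclisation), run here as a tandem aldol/Dieckmann sequence. The cyclopentane closes first in a 5-(enolexo)-exo-trig aldol and the cyclohexane second in a 6-(enolendo)-exo-trig acyl substitution, which together give the bicyclo[3.2.1]octane. The quaternary C-5 is dictated by the preset C-1, because the three-carbon bridge can span C-1 and C-5 on one face of the cyclopentane only and aldol adducts with the other C-5 configuration revert by retro-aldol; C-8 is set in the chelated aldolate, where the alkoxide oxygen lies cis to the methoxyacetyl group and away from the C-6 methyl, and is locked once the second ring has formed. The step needs C-5 to attack the aldehyde and C-3 the ester; this is secured by the higher electrophilicity of the aldehyde, by five- over seven-membered aldol closure, by the reversibility of every aldol step, and by the fact that only the C-3 enolate reaches the ester through a six-membered transition state. The non-nucleophilic base and the absence of an α-hydrogen at C-1 guard the α-formyl ester against deformylation and epimerisation.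

Step 15
Reactants: 21 (1S,5S,6R,7S,8S)-7-(3,4-dimethoxyphenyl)-4,8-dihydroxy-1,3-dimethoxy-6-methyl-5-(prop-2-en-1-yl)bicyclo[3.2.1]oct-3-en-2-one
Product: 22 (1S,5S,6R,7S,8S)-7-(3,4-dimethoxyphenyl)-8-hydroxy-1,2,3-trimethoxy-6-methyl-5-(prop-2-en-1-yl)bicyclo[3.2.1]oct-2-en-4-one
Conditions: MeOH, TsOH (cat.), 3 Å molecular sieves, 50 °C
Reagents that add atoms: methanol CO
Why: Acid-catalysed vinylogous ester formation should take place at C-2, the carbonyl made more electrophilic by the adjacent C-1 methoxy group, which leaves the C-4 carbonyl as the ketone and changes no stereocenter.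

Step 16
Reactants: 22 (1S,5S,6R,7S,8S)-7-(3,4-dimethoxyphenyl)-8-hydroxy-1,2,3-trimethoxy-6-methyl-5-(prop-2-en-1-yl)bicyclo[3.2.1]oct-2-en-4-one
Product: 24 (1S,5R,6R,7S,8S)-7-(3,4-dimethoxyphenyl)-8-hydroxy-1,3-dimethoxy-6-methyl-5-(prop-2-en-1-yl)bicyclo[3.2.1]oct-3-en-2-one, via allylic alcohol 23 (not isolated)
Conditions: i-Bu2AlH, CH2Cl2, −78 °C; then 1 M HCl, THF, rt
Reagents that add atoms: water O
Why: Stork–Danheiser transposition, in which 1,2-reduction of the C-4 carbonyl followed by acid hydrolysis of the C-2 enol ether with loss of water should return the C-2 ketone and leave C-4 as the enone CH, so that the temporary C-4 oxygen is removed.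

Step 17
Reactants: 24 (1S,5R,6R,7S,8S)-7-(3,4-dimethoxyphenyl)-8-hydroxy-1,3-dimethoxy-6-methyl-5-(prop-2-en-1-yl)bicyclo[3.2.1]oct-3-en-2-one
Product: 25 (1S,5R,6R,7S,8S)-7-(3,4-dimethoxyphenyl)-1,3-dimethoxy-6-methyl-2-oxo-5-(prop-2-en-1-yl)bicyclo[3.2.1]oct-3-en-8-yl acetate
Conditions: Ac2O, DMAP (cat.), pyridine, rt
Reagents that add atoms: acetic anhydride CC(=O)OC(C)=O
Why: DMAP-catalysed acylation of the hindered secondary alcohol gives the acetate with retention at C-8.

Step 18
Reactants: 25 (1S,5R,6R,7S,8S)-7-(3,4-dimethoxyphenyl)-1,3-dimethoxy-6-methyl-2-oxo-5-(prop-2-en-1-yl)bicyclo[3.2.1]oct-3-en-8-yl acetate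
Product: 27 (1S,3S,5S,6R,7S,8S)-7-(3,4-dimethoxyphenyl)-1,3-dimethoxy-6-methyl-2-oxo-5-(prop-2-en-1-yl)bicyclo[3.2.1]octan-8-yl acetate, via potassium enolate 26 (not isolated)
Conditions: K[HB(s-Bu)3], THF, −78 °C; then AcOH, −78 °C
Reagents that add atoms: none
Why: Conjugate hydride addition of the bulky trialkylborohydride to the enone, followed by kinetic protonation of the enolate at C-3 from the face syn to C-8 and opposite the endo aryl group at C-7, should place the C-3 methoxy group endo (3S) and give the target, provided base is avoided afterwards.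

**Compound list**

1 | dimethyl 2-methoxymalonate | COC(C(=O)OC)C(=O)OC | starting material
2 | 2-methoxypropane-1,3-diol | COC(CO)CO | intermediate
3 | rac-3-[(tert-butyldimethylsilyl)oxy]-2-methoxypropan-1-ol | COC(CO)CO[Si](C)(C)C(C)(C)C | intermediate
4 | rac-3-[(tert-butyldimethylsilyl)oxy]-2-methoxypropanoic acid | COC(CO[Si](C)(C)C(C)(C)C)C(=O)O | intermediate
5 | N,2-dimethoxy-N-methylacetamide | COCC(=O)N(C)OC | starting material
6 | 1-methoxybut-3-en-2-one | COCC(=O)C=C | intermediate
7 | 4-iodo-1,2-dimethoxybenzene | COc1ccc(I)cc1OC | starting material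
8 | (R)-but-3-yn-2-ol | C[C@@H](O)C#C | starting material
9 | (R)-4-(3,4-dimethoxyphenyl)but-3-yn-2-ol | C[C@@H](O)C#Cc1ccc(OC)c(OC)c1 | intermediate
10 | (2R,3Z)-4-(3,4-dimethoxyphenyl)but-3-en-2-ol | C[C@@H](O)/C=C\c1ccc(OC)c(OC)c1 | intermediate
11 | (2R,3Z)-4-(3,4-dimethoxyphenyl)but-3-en-2-yl 3-[(tert-butyldimethylsilyl)oxy]-2-methoxypropanoate (both epimers at the acyl α-carbon) | COC(CO[Si](C)(C)C(C)(C)C)C(=O)O[C@H](C)/C=C\c1ccc(OC)c(OC)c1 | intermediate
12 | (Z)-trimethylsilyl ketene acetal of 11 (Me3SiO cis to OMe) | CO/C(CO[Si](C)(C)C(C)(C)C)=C(\O[Si](C)(C)C)O[C@H](C)/C=C\c1ccc(OC)c(OC)c1 | intermediate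
13 | (2S,3S,4E)-2-{[(tert-butyldimethylsilyl)oxy]methyl}-3-(3,4-dimethoxyphenyl)-2-methoxyhex-4-enoic acid | O=C(O)[C@](OC)([C@@H](/C=C/C)c1ccc(OC)c(OC)c1)CO[Si](C)(C)C(C)(C)C | intermediate
14 | methyl (2S,3S,4E)-2-{[(tert-butyldimethylsilyl)oxy]methyl}-3-(3,4-dimethoxyphenyl)-2-methoxyhex-4-enoate | COC(=O)[C@](OC)([C@@H](/C=C/C)c1ccc(OC)c(OC)c1)CO[Si](C)(C)C(C)(C)C | intermediate
15 | methyl (2S,3S,4E)-2-{[(tert-butyldimethylsilyl)oxy]methyl}-3-(3,4-dimethoxyphenyl)-2,7-dimethoxy-6-oxohept-4-enoate | COC(=O)[C@](OC)([C@@H](/C=C/C(=O)COC)c1ccc(OC)c(OC)c1)CO[Si](C)(C)C(C)(C)C | intermediate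
16 | lithium enolate of the cuprate 1,4-adduct of 15 (C-5=C-6 enolate, 4S) | [Li+].COC(=O)[C@@](OC)(CO[Si](C)(C)C(C)(C)C)[C@H](c1ccc(OC)c(OC)c1)[C@@H](C)C=C([O-])COC | intermediate
17 | methyl (2S,3S,4R,5RS)-2-{[(tert-butyldimethylsilyl)oxy]methyl}-3-(3,4-dimethoxyphenyl)-2,7-dimethoxy-4-methyl-6-oxo-5-(prop-2-en-1-yl)heptanoate | COC(=O)[C@@](OC)(CO[Si](C)(C)C(C)(C)C)[C@H](c1ccc(OC)c(OC)c1)[C@@H](C)C(CC=C)C(=O)COC | intermediate
18 | methyl (2S,3S,4R,5RS)-3-(3,4-dimethoxyphenyl)-2-(hydroxymethyl)-2,7-dimethoxy-4-methyl-6-oxo-5-(prop-2-en-1-yl)heptanoate | COC(=O)[C@@](OC)(CO)[C@H](c1ccc(OC)c(OC)c1)[C@@H](C)C(CC=C)C(=O)COC | intermediate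
19 | methyl (2S,3S,4R,5RS)-3-(3,4-dimethoxyphenyl)-2-formyl-2,7-dimethoxy-4-methyl-6-oxo-5-(prop-2-en-1-yl)heptanoate | COC(=O)[C@@](OC)(C=O)[C@H](c1ccc(OC)c(OC)c1)[C@@H](C)C(CC=C)C(=O)COC | intermediate
20 | methyl (1S,2S,3R,4S,5S)-2-(3,4-dimethoxyphenyl)-5-hydroxy-1-methoxy-4-(methoxyacetyl)-3-methyl-4-(prop-2-en-1-yl)cyclopentane-1-carboxylate (present as its potassium alkoxide) | C=CC[C@]1(C(=O)COC)[C@H](C)[C@@H](c2ccc(OC)c(OC)c2)[C@@](OC)(C(=O)OC)[C@H]1O | intermediate
21 | (1S,5S,6R,7S,8S)-7-(3,4-dimethoxyphenyl)-4,8-dihydroxy-1,3-dimethoxy-6-methyl-5-(prop-2-en-1-yl)bicyclo[3.2.1]oct-3-en-2-one | C=CC[C@]12C(O)=C(OC)C(=O)[C@](OC)([C@H](c3ccc(OC)c(OC)c3)[C@H]1C)[C@H]2O | intermediate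
22 | (1S,5S,6R,7S,8S)-7-(3,4-dimethoxyphenyl)-8-hydroxy-1,2,3-trimethoxy-6-methyl-5-(prop-2-en-1-yl)bicyclo[3.2.1]oct-2-en-4-one | C=CC[C@]12C(=O)C(OC)=C(OC)[C@](OC)([C@H](c3ccc(OC)c(OC)c3)[C@H]1C)[C@H]2O | intermediate
23 | 7-(3,4-dimethoxyphenyl)-1,2,3-trimethoxy-6-methyl-5-(prop-2-en-1-yl)bicyclo[3.2.1]oct-2-ene-4,8-diol (other centers as in 22, C-4 epimers) | C=CC[C@]12C(O)C(OC)=C(OC)[C@](OC)([C@H](c3ccc(OC)c(OC)c3)[C@H]1C)[C@H]2O | intermediate
24 | (1S,5R,6R,7S,8S)-7-(3,4-dimethoxyphenyl)-8-hydroxy-1,3-dimethoxy-6-methyl-5-(prop-2-en-1-yl)bicyclo[3.2.1]oct-3-en-2-one | C=CC[C@]12C=C(OC)C(=O)[C@](OC)([C@H](c3ccc(OC)c(OC)c3)[C@H]1C)[C@H]2O | intermediate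
25 | (1S,5R,6R,7S,8S)-7-(3,4-dimethoxyphenyl)-1,3-dimethoxy-6-methyl-2-oxo-5-(prop-2-en-1-yl)bicyclo[3.2.1]oct-3-en-8-yl acetate | C=CC[C@]12C=C(OC)C(=O)[C@](OC)([C@H](c3ccc(OC)c(OC)c3)[C@H]1C)[C@H]2OC(C)=O | intermediate
26 | potassium C-2 enolate (C-2=C-3) from 1,4-reduction of 25 | [K+].C=CC[C@]12CC(OC)=C([O-])[C@](OC)([C@H](c3ccc(OC)c(OC)c3)[C@H]1C)[C@H]2OC(C)=O | intermediate
27 | (1S,3S,5S,6R,7S,8S)-7-(3,4-dimethoxyphenyl)-1,3-dimethoxy-6-methyl-2-oxo-5-(prop-2-en-1-yl)bicyclo[3.2.1]octan-8-yl acetate | C=CC[C@]12C[C@H](OC)C(=O)[C@](OC)([C@H](c3ccc(OC)c(OC)c3)[C@H]1C)[C@H]2OC(C)=O | target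

**Step count and risks**

Total: 18 steps. Longest linear sequence: 15 steps (steps 1–3 and 7–18, from 1 through 4 and 11 to 27).

Step 14 (key step). The less hindered C-3 enolate may add to the aldehyde in a seven-membered aldol that is drained by dehydration, or the α-formyl ester may be deformylated by alkoxide (retro-Claisen cleavage), so that the two ring closures do not mesh. The fallback sets out from 17 and reverses the order of ring formation in separate operations. KOt-Bu in THF should close the only enolisable β-diketone available, the enolised 4-allylcycloheptane-1,3-dione silyl ether F1 (Dieckmann condensation of the C-3 enolate with the ester). HF·pyridine should then give the primary alcohol F2 and Dess–Martin oxidation the aldehyde F3. The dianion of F3 (LDA, 2.2 equiv, THF, −78 °C) can form only at C-5 because C-1 carries no hydrogen; it should add across the ring to the aldehyde and return the route to 21.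

Step 8. β-Elimination of the silyloxide from the ester enolate before O-silylation, or loss of the chelated enolate geometry, would erode the configuration at C-2.

Step 15. Enol ether formation may occur at the C-4 instead of the C-2 carbonyl, since both are flanked by quaternary carbons; after step 16 this would lead to the transposed enone. The fallback sets out from 21. O-Sulfonylation of the more electron-rich C-4 enol oxygen (N-phenylbis(trifluoromethanesulfonimide), Et3N, CH2Cl2) should give the C-4 enol triflate F4. Palladium-catalysed formate reduction (Pd(OAc)2, PPh3, HCO2H, Et3N, DMF) then replaces the triflate by hydrogen and returns the route to 24 without passing through 22.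

**Further compounds**

F1 | step 14 | 4-allyl-7-{[(tert-butyldimethylsilyl)oxy]methyl}-6-(3,4-dimethoxyphenyl)-3-hydroxy-2,7-dimethoxy-5-methylcyclohept-2-en-1-one (C-5, C-6, C-7 as in 17; C-4 epimers) | C=CCC1C(O)=C(OC)C(=O)[C@@](OC)(CO[Si](C)(C)C(C)(C)C)[C@H](c2ccc(OC)c(OC)c2)[C@H]1C
F2 | step 14 | 4-allyl-6-(3,4-dimethoxyphenyl)-3-hydroxy-7-(hydroxymethyl)-2,7-dimethoxy-5-methylcyclohept-2-en-1-one (stereocenters as in F1) | C=CCC1C(O)=C(OC)C(=O)[C@@](OC)(CO)[C@H](c2ccc(OC)c(OC)c2)[C@H]1C
F3 | step 14 | 5-allyl-7-(3,4-dimethoxyphenyl)-4-hydroxy-1,3-dimethoxy-6-methyl-2-oxocyclohept-3-ene-1-carbaldehyde (stereocenters as in F1) | C=CCC1C(O)=C(OC)C(=O)[C@@](OC)(C=O)[C@H](c2ccc(OC)c(OC)c2)[C@H]1C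
F4 | step 15 | (1S,5S,6R,7S,8S)-7-(3,4-dimethoxyphenyl)-8-hydroxy-1,3-dimethoxy-6-methyl-2-oxo-5-(prop-2-en-1-yl)bicyclo[3.2.1]oct-3-en-4-yl trifluoromethanesulfonate | C=CC[C@]12C(OS(=O)(=O)C(F)(F)F)=C(OC)C(=O)[C@](OC)([C@H](c3ccc(OC)c(OC)c3)[C@H]1C)[C@H]2O
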